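Ask where the substrate of this flask ends up by 12 d, and whether the reaction has stopped by then.

in all of them: precatalyst 4.6 mM

| flask | substrate | remark | time |
|---|---|---|---|
| Thursday's | 0.94 M (fed, over 20 h) | run made earlier; the fed solution adds 0.50 times the starting volume |  |
| Friday's | 2.1 M (fed, over 20 h) | run made earlier; the fed solution adds 0.50 times the starting volume |  |
| flask | 1.4 M (fed, over 20 h) | the fed solution adds 0.50 times the starting volume | 12 d |

| run | time / d | substrate / % | target / % | side product B / % |
|---|---|---|---|---|
| Thursday's | 0.833 | 66.4 | 29.9 | 2.5 |
| Thursday's | 2.50 | 9.0 | 62.9 | 23.0 |
| Thursday's | 5.00 | 0 | 71.1 | 26.6 |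
| Thursday's | 8.00 | 0.6 | 71.4 | 27.4 |
| Friday's | 0.625 | 54.6 | 17.2 | 5.7 |
| Friday's | 1.25 | 38.5 | 40.6 | 20.0 |
| Friday's | 3.00 | 3.2 | 54.1 | 41.4 |
| Friday's | 8.00 | 0 | 56.1 | 43.1 |

(each reading ± 1 percentage point)

- at 12 d, what has stopped the reaction, if anything has (it is still moving / no working catalyst is left / all of the substrate has reacted)
- conversion of substrate at 12 d
- amount of target at 12 d, in percent of the substrate charged
- amount of side product B at 12 d, in percent of the substrate charged

- in percentages every species weighs as the substrate in it: one side product B counts as two
- charges are per starting volume, the dose included; the dosed solution carries all of it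
- the reaction counts as stopped when no species that holds the substrate changes by six tenths of a point or more over the second half of the time
- percentages count the whole charge, also what has not yet gone in

Start from the end state. Read Thursday's last rows: target holds at 71.1% and 71.4% with substrate at 0% and 0.6%. So take target as stable once substrate is gone. B lags: at 0.833 d Thursday's run shows 2.5% of B beside 29.9% of target. So suppose substrate goes two ways, to target, and together with target to B, each first order in [substrate]. Time then drops out of the split. B made per target made is [target]/(K − [target]), with K the level of target at which both ways run equally.

Now estimate K. Put the midway level m = [target]/2 into that ratio, counting B in molecules per starting volume. Then K = m(1 + target/B). Thursday's last row gives 2.08 M, and Friday's gives 2.12 M.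

Object: K may shift with the charge. But Friday's charge is larger and the two values lie close. Object: the feed dilutes. But target and whatever the precatalyst gives dilute alike, and the precatalyst charge is 4.6 mM in each flask. Keep 2.10 M, the crossover level, a selectivity factor in concentration units.

Solve the rule for this flask, with the charge equal to target plus twice B, B counted in molecules. It gives 0.905 M of target, which is 64.6%, and 35.4% of B.

Object: the reaction may stall. Thursday's readings show substrate falling after the feed at about 1.20 d⁻¹, a half-life of about 0.578 d, far shorter than 12 d. Friday's larger charge read 0% of substrate at 8.00 d on the same precatalyst charge. So expect this flask, like Friday's at 0%, to have its substrate used up by 12 d.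

The forecast gives all of the substrate has reacted, conversion 100%, target 65.2% and B 34.6%: “Only selectivity needs estimating.”

At 12 d the flask shows: all of the substrate has reacted, conversion >99.9%, target 63.3%, B 35.2%. In this flask side product A holds 1.55%, which the two-way reckoning does not have. Put the flask's own end amounts into the rule: K comes to 2.03 M, beside 2.10 M from the runs.

    substrate + catalyst → catalyst + target (k = 12.0 M⁻¹ h⁻¹)
    substrate → side product A (k = 7.40 × 10⁻⁴ h⁻¹)
    2 substrate → homo dimer (k = 1.30 × 10⁻⁵ M⁻¹ h⁻¹)
    precatalyst → catalyst (k = 1.10 h⁻¹)
    substrate + target → side product B (k = 0.0250 M⁻¹ h⁻¹)

With its constants held, the scheme makes K proportional to catalyst. So for the neighbour flask with 0.018 M of precatalyst, scale K to 8.23 M. The rule then gives 86.3% of target, and the computed neighbour flask gives 86.3%.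

All runs are simulated with constants of no real substance, and the scatter is random.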